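An easy step first: the autumn run stands flat from its first reading at 3.00 h, and you give the flask far longer, 3.0 d, so divide time out.

| flask | first end groups | second end groups | protic impurity | remark | time |
|---|---|---|---|---|---|
| autumn | 0.30 M | 0.20 M | 0.015 M | run made earlier |  |
| midnight | 0.30 M | 0.45 M | 0.015 M | run made earlier |  |
| dawn | 0.45 M | 0.30 M | 0.015 M | run made earlier |  |
| flask | 0.30 M | 0.300 M | 0.0150 M |  | 3.0 d |

| run | time / h | first end groups / % | links / % |
|---|---|---|---|
| autumn | 3.00 | 37.1 | 6.2 |
| autumn | 8.00 | 36.0 | 6.5 |
| autumn | 20.0 | 36.9 | 6.3 |
| autumn | 40.0 | 36.2 | 6.2 |
| midnight | 10.0 | 0 | 25.0 |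
| midnight | 20.0 | 0.2 | 24.7 |
| midnight | 30.0 | 0 | 23.6 |
| midnight | 40.0 | 0.1 | 24.8 |
| dawn | 10.0 | 35.4 | 10.2 |
| dawn | 20.0 | 35.9 | 9.4 |
| dawn | 30.0 | 36.5 | 9.1 |
| dawn | 40.0 | 36.0 | 8.7 |

(scatter of a reading: 0.5 percentage points)

- the earlier runs were read with a standard deviation of 0.5 percentage points

1. share of the first end groups used up at 3.0 d
2. links at 3.0 d, in percent of the first end groups charged

Take the rate of links over the rate of all other use of first end groups. My reckoning supposes that this ratio equals the second end groups present divided by a fixed amount, so first end groups cancel as well. In the midnight run, 24.5% of the first end groups became links while second end groups, less the impurity's share, averaged 0.285 M. That gives a balance amount of 0.877 M, a selectivity factor in concentration form.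

In the flask, 0.285 M of second end groups is available, so links start at 24.5% of the use. I expect that share to drop as second end groups fall towards zero, averaging 14.0%. I reckon 95.0% used and 13.3% links.

The forecast says 96.5% and 14.5%, with links above mine, and holds that “Three days is ample, even near balance.”

The flask gives 95.2% used and 13.4% links.

    first end groups + second end groups → links (k = 0.00530 /M/s)
    first end groups + second end groups → rings, rate k2*[first end groups] as long as [second end groups] is above zero (k = 0.00450 /s)
    second end groups + protic impurity → quenched reagent (k = 0.0670 /M/s)

The balance amount gave 13.3% for the flask, beside the 13.4% it shows. Now take the neighbour charged with 0.75 M of second end groups, where first end groups are used to 100%. Its second end groups average 0.585 M, so the same balance amount gives 40.0% links. That neighbour ends with 40.7% links.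

The runs were computed with constants of no real substance, and the scatter is random.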